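Ring C is disconnected at C3–C4. The C3 carbinol is trans to the C2 aryl group and C4 is an unsubstituted benzylic CH2 on ring A, so both map onto a C3=C4 alkene that C2 can steer in a hydroboration. Ring-closing metathesis forms this alkene and closes ring C in one operation from a diene that already holds rings A, B and the galloyl ester: a 2-vinylaryl (S)-1-arylallyl ether. C4 is the formyl carbon of 2,4,6-trihydroxybenzaldehyde, whose hydrogen bonds tell O7, O1 and O5 apart without extra protecting groups. C2 comes from an iridium-catalysed asymmetric allylic etherification.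

Key step: step 7

Numbering: flavan numbering is used (O1, C2, C3, C4, C4a, C5–C8, C8a). Ring A is the benzo ring, ring B the catechol ring and ring C the pyran ring.

Assumption: the (Sa,Sc,Sc) antipode of the phosphoramidite ligand is taken to deliver the (S)-ether 7. If the sense of induction is the opposite, the (Ra,Rc,Rc) antipode is used and nothing else changes.

Step 1
Reactants: 1 2,4,6-trihydroxybenzaldehyde
Product: 2 4-(benzyloxy)-2,6-dihydroxybenzaldehyde
Conditions: BnBr (1.0 equiv), CsHCO3, MeCN, 60 °C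
Reagents that add atoms: benzyl bromide, BrCc1ccccc1
Why: Williamson ether synthesis; the 4-OH is para to the formyl group and is the only phenol not hydrogen-bonded to it, so it is the most acidic and accessible one and should be alkylated selectively by one equivalent of benzyl bromide with a weak base.

Step 2
Reactants: 3 3,4-bis(benzyloxy)benzaldehyde
Product: 4 1,2-bis(benzyloxy)-4-vinylbenzene
Conditions: MePPh3Br, KOt-Bu, THF, 0 °C to rt
Reagents that add atoms: methyltriphenylphosphonium bromide, C[P+](c1ccccc1)(c1ccccc1)c1ccccc1.[Br-]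
Why: Wittig methylenation of an aromatic aldehyde with a non-stabilised ylide, to which the benzyl ethers are inert.

Step 3
Reactants: 4 1,2-bis(benzyloxy)-4-vinylbenzene; 5 allyl methyl carbonate (3 equiv)
Product: 6 (E)-3-[3,4-bis(benzyloxy)phenyl]allyl methyl carbonate
Conditions: second-generation Hoveyda–Grubbs catalyst RuCl2(=CH-C6H4-2-O-i-Pr)(SIMes) (3 mol%), CH2Cl2, 40 °C
Reagents that add atoms: none
Why: Olefin cross-metathesis between a slowly homodimerising styrene and an excess of a rapidly exchanging allylic carbonate should give the conjugated (E)-alkene under thermodynamic control.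

Step 4
Reactants: 2 4-(benzyloxy)-2,6-dihydroxybenzaldehyde; 6 (E)-3-[3,4-bis(benzyloxy)phenyl]allyl methyl carbonate
Product: 7 (S)-4-(benzyloxy)-2-{1-[3,4-bis(benzyloxy)phenyl]allyloxy}-6-hydroxybenzaldehyde
Conditions: [Ir(cod)Cl]2 (2 mol%), (Sa,Sc,Sc)-N,N-bis(1-phenylethyl)dinaphtho[2,1-d:1',2'-f][1,3,2]dioxaphosphepin-4-amine (4 mol%), TBD (8 mol%, pre-activation), THF, rt
Reagents that add atoms: none
Why: Iridium-catalysed asymmetric allylic etherification; the cyclometalated iridium phosphoramidite ionises 6 to a π-allyl complex that the phenoxide of 2 (formed by the released methoxide) attacks at the aryl-bearing terminus, the ligand fixing the face and hence the (S) centre that becomes C2, while the second ortho OH stays hydrogen-bonded to the formyl group and so resists a second alkylation.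

Step 5
Reactants: 7 (S)-4-(benzyloxy)-2-{1-[3,4-bis(benzyloxy)phenyl]allyloxy}-6-hydroxybenzaldehyde
Product: 8 (S)-5-(benzyloxy)-3-{1-[3,4-bis(benzyloxy)phenyl]allyloxy}-2-vinylphenol
Conditions: MePPh3Br (3.5 equiv), KOt-Bu (3.3 equiv), THF, 0 °C to rt; pH 7 work-up, used without storage
Reagents that add atoms: methyltriphenylphosphonium bromide, C[P+](c1ccccc1)(c1ccccc1)c1ccccc1.[Br-]
Why: Wittig methylenation of a salicylaldehyde with excess ylide (one equivalent is spent on the phenol), the salt being kept in slight excess over the base so that no free alkoxide can touch the C2–H of the allylic ether.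

Step 6
Reactants: 8 (S)-5-(benzyloxy)-3-{1-[3,4-bis(benzyloxy)phenyl]allyloxy}-2-vinylphenol; 9 3,4,5-tris(benzyloxy)benzoic acid
Product: 10 (S)-5-(benzyloxy)-3-{1-[3,4-bis(benzyloxy)phenyl]allyloxy}-2-vinylphenyl 3,4,5-tris(benzyloxy)benzoate
Conditions: DCC, DMAP (cat.), CH2Cl2, 0 °C to rt
Reagents that add atoms: none
Why: Steglich esterification; DMAP relays the O-acylisourea of 9 to the only free hydroxyl group of 8, which fixes the galloyl group on O5 and also stabilises the sensitive vinylphenol.

Step 7
Reactants: 10 (S)-5-(benzyloxy)-3-{1-[3,4-bis(benzyloxy)phenyl]allyloxy}-2-vinylphenyl 3,4,5-tris(benzyloxy)benzoate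
Product: 11 (S)-7-(benzyloxy)-2-[3,4-bis(benzyloxy)phenyl]-2H-chromen-5-yl 3,4,5-tris(benzyloxy)benzoate
Conditions: second-generation Grubbs catalyst RuCl2(=CHPh)(PCy3)(SIMes) (5 mol%), 1,4-benzoquinone (10 mol%), CH2Cl2 (5 mM), 40 °C, dark
Reagents that add atoms: none
Why: Ring-closing olefin metathesis: the benzylidene catalyst should initiate at the less hindered allylic vinyl group (C3=CH2), the resulting C3 alkylidene adds [2+2] across the neighbouring styrene C4=CH2, and cycloreversion of the ruthenacyclobutane forms the C3=C4 double bond, with loss of ethylene making the step irreversible. The closest known reaction type is the RCM of 2-vinylaryl 1-substituted allyl ethers to 2-substituted 2H-chromenes. Ring C closes as a six-membered ring with an endocyclic cis alkene, because the ortho relation of O1 and C4 on ring A holds both alkenes within reach. No stereocentre is created; C2 lies outside the reacting π systems and is carried through unchanged, and the new planar C3=C4 unit is what lets C2 dictate C3 in step 8. The step needs cyclisation to win over dimerisation and over hydride-induced isomerisation of the allyl ether, which high dilution and 1,4-benzoquinone should secure, and it needs exclusion of light and a temperature of at most 40 °C because 2H-chromenes can racemise through reversible oxa-6π ring opening.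

Step 8
Reactants: 11 (S)-7-(benzyloxy)-2-[3,4-bis(benzyloxy)phenyl]-2H-chromen-5-yl 3,4,5-tris(benzyloxy)benzoate
Product: 13 (2R,3S)-7-(benzyloxy)-2-[3,4-bis(benzyloxy)phenyl]-3-hydroxychroman-5-yl 3,4,5-tris(benzyloxy)benzoate, via C3-borane 12 (not isolated)
Conditions: BH3·THF, THF, 0 °C; then 30% H2O2, pH 7 phosphate buffer, 0 °C to rt
Reagents that add atoms: borane–tetrahydrofuran, B.C1CCOC1 (boron stays only in 12); hydrogen peroxide, OO
Why: Hydroboration–oxidation of a flav-3-ene; boron and hydrogen add syn, boron going to C3 (made electron-rich by the O1 and O7 donors of ring A and less shielded than C4 next to the peri 5-O-galloyl group) from the face opposite to the C2 aryl group, and oxidation with retention gives the 2,3-trans (3S) alcohol while the buffered peroxide should spare the aryl ester.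

Step 9
Reactants: 13 (2R,3S)-7-(benzyloxy)-2-[3,4-bis(benzyloxy)phenyl]-3-hydroxychroman-5-yl 3,4,5-tris(benzyloxy)benzoate
Product: 14 catechin 5-O-gallate, (2R,3S)-2-(3,4-dihydroxyphenyl)-3,7-dihydroxychroman-5-yl 3,4,5-trihydroxybenzoate
Conditions: H2 (1 atm), Pd(OH)2/C, THF/MeOH, rt
Reagents that add atoms: none
Why: Catalytic hydrogenolysis removes all six benzyl ethers under neutral conditions that should leave the aryl ester, the cyclic C2–O1 ether and both stereocentres untouched.

Compound list
1 | 2,4,6-trihydroxybenzaldehyde | O=Cc1c(O)cc(O)cc1O | starting material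
2 | 4-(benzyloxy)-2,6-dihydroxybenzaldehyde | O=Cc1c(O)cc(OCc2ccccc2)cc1O | intermediate
3 | 3,4-bis(benzyloxy)benzaldehyde | O=Cc1ccc(OCc2ccccc2)c(OCc2ccccc2)c1 | starting material
4 | 1,2-bis(benzyloxy)-4-vinylbenzene | C=Cc1ccc(OCc2ccccc2)c(OCc2ccccc2)c1 | intermediate
5 | allyl methyl carbonate | C=CCOC(=O)OC | starting material
6 | (E)-3-[3,4-bis(benzyloxy)phenyl]allyl methyl carbonate | COC(=O)OC/C=C/c1ccc(OCc2ccccc2)c(OCc2ccccc2)c1 | intermediate
7 | (S)-4-(benzyloxy)-2-{1-[3,4-bis(benzyloxy)phenyl]allyloxy}-6-hydroxybenzaldehyde | C=C[C@@H](c1ccc(OCc2ccccc2)c(OCc2ccccc2)c1)Oc1cc(OCc2ccccc2)cc(O)c1C=O | intermediate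
8 | (S)-5-(benzyloxy)-3-{1-[3,4-bis(benzyloxy)phenyl]allyloxy}-2-vinylphenol | C=C[C@@H](c1ccc(OCc2ccccc2)c(OCc2ccccc2)c1)Oc1cc(OCc2ccccc2)cc(O)c1C=C | intermediate
9 | 3,4,5-tris(benzyloxy)benzoic acid | OC(=O)c1cc(OCc2ccccc2)c(OCc2ccccc2)c(OCc2ccccc2)c1 | starting material
10 | (S)-5-(benzyloxy)-3-{1-[3,4-bis(benzyloxy)phenyl]allyloxy}-2-vinylphenyl 3,4,5-tris(benzyloxy)benzoate | C=C[C@@H](c1ccc(OCc2ccccc2)c(OCc2ccccc2)c1)Oc1cc(OCc2ccccc2)cc(OC(=O)c2cc(OCc3ccccc3)c(OCc3ccccc3)c(OCc3ccccc3)c2)c1C=C | intermediate
11 | (S)-7-(benzyloxy)-2-[3,4-bis(benzyloxy)phenyl]-2H-chromen-5-yl 3,4,5-tris(benzyloxy)benzoate | O=C(Oc1cc(OCc2ccccc2)cc2c1C=C[C@@H](c1ccc(OCc3ccccc3)c(OCc3ccccc3)c1)O2)c1cc(OCc2ccccc2)c(OCc2ccccc2)c(OCc2ccccc2)c1 | intermediate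
12 | (2S,3S)-3-boranyl-7-(benzyloxy)-2-[3,4-bis(benzyloxy)phenyl]chroman-5-yl 3,4,5-tris(benzyloxy)benzoate (C3-borane, boron trans to the C2 aryl group) | O=C(Oc1cc(OCc2ccccc2)cc2c1C[C@H](B)[C@@H](c1ccc(OCc3ccccc3)c(OCc3ccccc3)c1)O2)c1cc(OCc2ccccc2)c(OCc2ccccc2)c(OCc2ccccc2)c1 | intermediate
13 | (2R,3S)-7-(benzyloxy)-2-[3,4-bis(benzyloxy)phenyl]-3-hydroxychroman-5-yl 3,4,5-tris(benzyloxy)benzoate | O=C(Oc1cc(OCc2ccccc2)cc2c1C[C@H](O)[C@@H](c1ccc(OCc3ccccc3)c(OCc3ccccc3)c1)O2)c1cc(OCc2ccccc2)c(OCc2ccccc2)c(OCc2ccccc2)c1 | intermediate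
14 | catechin 5-O-gallate, (2R,3S)-2-(3,4-dihydroxyphenyl)-3,7-dihydroxychroman-5-yl 3,4,5-trihydroxybenzoate | O=C(Oc1cc(O)cc2c1C[C@H](O)[C@@H](c1ccc(O)c(O)c1)O2)c1cc(O)c(O)c(O)c1 | target

Total step count: 9. Longest linear sequence: 8 steps (steps 2 to 9, from 3). The branch from 1 runs over 7 steps.

Steps most likely to fail

1. Step 4.
- Risk: The hydrogen-bonded, electron-poor phenoxide may attack the π-allyl complex too slowly. Ring carbon may compete with oxygen as the nucleophilic site. Re-ionisation of the product ether may erode branched selectivity and enantiopurity.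
- Fallback (from 2, back at 8): One ortho OH of 2 is silylated (TBSCl, imidazole, DMF) to 4-(benzyloxy)-2-[(tert-butyldimethylsilyl)oxy]-6-hydroxybenzaldehyde F1. Wittig methylenation (MePPh3Br, KOt-Bu) then gives the electron-rich nucleophile 5-(benzyloxy)-3-[(tert-butyldimethylsilyl)oxy]-2-vinylphenol F2. This belongs to the 2-vinylphenol class for which the etherification is best established. The same [Ir(cod)Cl]2/phosphoramidite catalyst couples F2 with 6 to the (S)-configured silyl-protected diene ether F3. Treatment with n-Bu4NF in THF releases 8.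

2. Step 8.
- Risk: Boron may be placed partly at C4. The C3-borane, which is antiperiplanar to the C2–O1 bond, may eliminate with opening of ring C. The aryl gallate may suffer reduction or perhydrolysis.
- Fallback (from 11, back at 14): Epoxidation of 11 with dimethyldioxirane (acetone/CH2Cl2, −20 °C) should occur on the face opposite to the C2 aryl group. It gives the 2,3-trans 3,4-epoxyflavan gallate F4, which is used crude. Hydrogenolysis (H2, Pd(OH)2/C, THF/EtOAc) should cleave the benzylic C4–O bond of the epoxide together with the six benzyl ethers. The C3–O bond stays intact, so 14 is reached directly.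

3. Step 5.
- Risk: Deprotonation of the ortho phenol deactivates the already electron-rich aldehyde towards the ylide. The basic medium may isomerise or racemise the doubly activated allylic ether. The free vinylphenol may oligomerise on handling.
- Fallback (from 7, back at 10): The order is inverted. Compound 7 is first esterified with 9 (DCC, DMAP, CH2Cl2) to the (S)-configured formyl gallate F5. The aldehyde, now free of any acidic phenol, is then methylenated under neutral conditions by rhodium-catalysed methylenation (RhCl(PPh3)3 cat., Me3SiCHN2, PPh3, i-PrOH, THF, rt). These conditions tolerate esters and give 10.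

Further compounds
F1 | step 4 | 4-(benzyloxy)-2-[(tert-butyldimethylsilyl)oxy]-6-hydroxybenzaldehyde | O=Cc1c(O)cc(OCc2ccccc2)cc1O[Si](C)(C)C(C)(C)C
F2 | step 4 | 5-(benzyloxy)-3-[(tert-butyldimethylsilyl)oxy]-2-vinylphenol | C=Cc1c(O)cc(OCc2ccccc2)cc1O[Si](C)(C)C(C)(C)C
F3 | step 4 | (S)-{5-(benzyloxy)-3-{1-[3,4-bis(benzyloxy)phenyl]allyloxy}-2-vinylphenoxy}(tert-butyl)dimethylsilane | C=C[C@@H](c1ccc(OCc2ccccc2)c(OCc2ccccc2)c1)Oc1cc(OCc2ccccc2)cc(O[Si](C)(C)C(C)(C)C)c1C=C
F4 | step 8 | (2R)-7-(benzyloxy)-2-[3,4-bis(benzyloxy)phenyl]-3,4-epoxychroman-5-yl 3,4,5-tris(benzyloxy)benzoate, epoxide oxygen anti to the C2 aryl group | O=C(Oc1cc(OCc2ccccc2)cc2c1[C@@H]3O[C@@H]3[C@@H](c1ccc(OCc3ccccc3)c(OCc3ccccc3)c1)O2)c1cc(OCc2ccccc2)c(OCc2ccccc2)c(OCc2ccccc2)c1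
F5 | step 5 | (S)-5-(benzyloxy)-3-{1-[3,4-bis(benzyloxy)phenyl]allyloxy}-2-formylphenyl 3,4,5-tris(benzyloxy)benzoate | C=C[C@@H](c1ccc(OCc2ccccc2)c(OCc2ccccc2)c1)Oc1cc(OCc2ccccc2)cc(OC(=O)c2cc(OCc3ccccc3)c(OCc3ccccc3)c(OCc3ccccc3)c2)c1C=O
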